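**Retrosynthetic overview**

1. Feature: ring A (C1–C5, C10; labdane numbering) carries no functional group and meets ring B only at C5 and C10, between quaternary C4 (gem-dimethyl) and quaternary C10 (angular methyl). It is cut at C4–C5 and C1–C10, giving ring-B enone 7 and 4-methylpent-4-enal 11.
2. Ring B is taken from an arene: 4-methoxy-3-methylphenol → quinone monoketal → enantioselective methyl conjugate addition (sets C8) → 1,3-cis reduction (sets C6) → enone 7.
3. Spiro centre C9 and side chain: C9 ketone → C9=C11 → α-epoxide → 3-furylmethyl Grignard (C11–C12).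
4. Furan → butenolide (singlet oxygen, then borohydride), oxa-Michael closure C9–O–C13; last, C6 inversion by oxidation/reduction and acetylation.
5. Ring order: B (from the arene) → A (step 8) → butenolide → tetrahydrofuran.

Key step: step 8

Remark: labdane numbering and α/β descriptors are used for all bicyclic compounds (α = face opposite the C10 methyl); the sense of induction in step 2 is assumed for the (S,R,R)-ligand and would be checked on 4, the antipodal ligand being used if needed.

**Route**

Step 1
Reactants: 1 4-methoxy-3-methylphenol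
Product: 2 4,4-dimethoxy-3-methylcyclohexa-2,5-dien-1-one
Conditions: PhI(OAc)2 (1.1 equiv), MeOH, 0 °C
Reagents that add atoms: methanol, CO
Why: Oxidative dearomatisation of a para-methoxyphenol by a λ3-iodane in methanol (quinone monoketal formation) is reliable and creates no stereocentre.

Step 2
Reactants: 2 4,4-dimethoxy-3-methylcyclohexa-2,5-dien-1-one
Product: 4 (R)-4,4-dimethoxy-3,5-dimethylcyclohex-2-en-1-one, via methylzinc enolate 3 (not isolated)
Conditions: Me2Zn (1.5 equiv), Cu(OTf)2 (2 mol%), (S,R,R)-O,O'-(1,1'-binaphthyl-2,2'-diyl)-N,N-bis(1-phenylethyl)phosphoramidite (4 mol%), toluene, −25 °C; aq. NH4Cl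
Reagents that add atoms: dimethylzinc, C[Zn]C
Why: Copper/phosphoramidite-catalysed enantioselective conjugate addition of a dialkylzinc to a quinone monoketal; methyl should add only to the unsubstituted β-carbon C5 (C3 is blocked by its methyl group), and the ligand-controlled face of attack should set this carbon (labdane C8) as R.

Step 3
Reactants: 4 (R)-4,4-dimethoxy-3,5-dimethylcyclohex-2-en-1-one
Product: 5 (1S,5R)-4,4-dimethoxy-3,5-dimethylcyclohex-2-en-1-ol
Conditions: NaBH4, CeCl3·7H2O, MeOH, −78 °C
Reagents that add atoms: none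
Why: Luche 1,2-reduction; hydride should add to the carbonyl face anti to the C5 methyl (the usual outcome for 5-substituted cyclohexenones), giving the 1,3-cis alcohol (labdane 6α-OH).

Step 4
Reactants: 5 (1S,5R)-4,4-dimethoxy-3,5-dimethylcyclohex-2-en-1-ol
Product: 6 tert-butyl{[(1S,5R)-4,4-dimethoxy-3,5-dimethylcyclohex-2-en-1-yl]oxy}dimethylsilane
Conditions: TBSCl, imidazole, DMF, rt
Reagents that add atoms: tert-butyldimethylsilyl chloride, CC(C)(C)[Si](C)(C)Cl
Why: Standard silylation of a secondary allylic alcohol under basic conditions that leave the dimethyl ketal intact.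

Step 5
Reactants: 6 tert-butyl{[(1S,5R)-4,4-dimethoxy-3,5-dimethylcyclohex-2-en-1-yl]oxy}dimethylsilane
Product: 7 (4S,6R)-4-[(tert-butyldimethylsilyl)oxy]-2,6-dimethylcyclohex-2-en-1-one
Conditions: PPTS (10 mol%), acetone/H2O (10:1), rt
Reagents that add atoms: water, O
Why: Mild acid-catalysed hydrolysis of an allylic dimethyl ketal, which a secondary TBS ether survives; the C6 methyl remains cis to the silyloxy group (both pseudo-equatorial).

Step 6
Reactants: 8 2-methylprop-2-en-1-ol (methallyl alcohol); 9 ethyl vinyl ether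
Product: 10 3-(ethenyloxy)-2-methylprop-1-ene (methallyl vinyl ether)
Conditions: Hg(OAc)2 (5 mol%), 9 as solvent, reflux; K2CO3; distil
Reagents that add atoms: none
Why: Mercury(II)-catalysed transvinylation (vinyl ether exchange) of a primary allylic alcohol, driven by the excess of ethyl vinyl ether.

Step 7
Reactants: 10 3-(ethenyloxy)-2-methylprop-1-ene
Product: 11 4-methylpent-4-enal
Conditions: neat, sealed tube, 150 °C; distil
Reagents that add atoms: none
Why: Claisen [3,3]-sigmatropic rearrangement of an allyl vinyl ether gives the γ,δ-unsaturated aldehyde; no stereocentre is formed.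

Step 8
Reactants: 7 (4S,6R)-4-[(tert-butyldimethylsilyl)oxy]-2,6-dimethylcyclohex-2-en-1-one; 11 4-methylpent-4-enal
Product: 13 6α-[(tert-butyldimethylsilyl)oxy]-1α-hydroxy-4,4,8α,10β-tetramethyl-trans-decalin-9-one, via Giese adduct enolate 12 (not isolated)
Conditions: Fe(acac)3 (30 mol%), PhSiH3 (2.5 equiv), EtOH/(CH2OH)2 (5:1), 0 °C → rt, 11 (2 equiv) added slowly
Reagents that add atoms: none
Why: An iron hydride formed from Fe(acac)3 and the silane transfers a hydrogen atom to the CH2 terminus of the 1,1-disubstituted alkene of 11; the tertiary C4 radical adds to the enone β-carbon C5 of 7, the resulting C10 radical is reduced to the iron enolate 12, and this adds to the tethered aldehyde C1. The closest known reaction type is the iron-hydride-initiated radical conjugate addition–aldol (radical–polar crossover) annulation of unsaturated aldehydes with cyclic enones. Ring A closes by a 6-(enolexo)-exo-trig aldol addition that forms C1–C10 after C4–C5 has been made intermolecularly. C5 is set by attack of the bulky radical on the face anti to the neighbouring C6 silyloxy group; C10 is set in a chair aldol transition state with the C4 substituent on C5 equatorial and C1 bonding to the α-face of the enolate, so the methyl ends β and the fusion trans; C1 should carry an axial (1α) hydroxyl from the iron-bridged closed transition state and is removed in steps 9–10 in any case; C8, α to the ketone, keeps or equilibrates to the equatorial 8α-methyl. The step needs hydrogen-atom transfer to the electron-rich alkene of 11 in preference to the enone (secured by the polarity preference of metal-hydride HAT), π-facial selectivity at C5 (secured by the OTBS group) and trans fusion (secured by the equatorial C5 and C8 substituents in the chair transition state).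

Step 9
Reactants: 13 6α-[(tert-butyldimethylsilyl)oxy]-1α-hydroxy-4,4,8α,10β-tetramethyl-trans-decalin-9-one
Product: 14 6α-[(tert-butyldimethylsilyl)oxy]-4,4,8α,10β-tetramethyl-trans-decal-1-en-9-one
Conditions: Martin sulfurane (1.5 equiv), CH2Cl2, 0 °C → rt
Reagents that add atoms: none
Why: Martin sulfurane dehydration of a hindered secondary alcohol under non-basic conditions (no retro-aldol); the axial C1 alkoxysulfonium should eliminate with the trans-diaxial H2β (E2), C2 being the only β-carbon that bears hydrogen because C10 is quaternary.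

Step 10
Reactants: 14 6α-[(tert-butyldimethylsilyl)oxy]-4,4,8α,10β-tetramethyl-trans-decal-1-en-9-one
Product: 15 6α-[(tert-butyldimethylsilyl)oxy]-4,4,8α,10β-tetramethyl-trans-decalin-9-one
Conditions: H2 (1 atm), 10% Pd/C, EtOAc, rt
Reagents that add atoms: none
Why: Catalytic hydrogenation of a cis-disubstituted ring alkene; ketone and silyl ether are inert and no stereocentre is created.

Step 11
Reactants: 15 6α-[(tert-butyldimethylsilyl)oxy]-4,4,8α,10β-tetramethyl-trans-decalin-9-one
Product: 16 6α-[(tert-butyldimethylsilyl)oxy]-4,4,8α,10β-tetramethyl-9-methylene-trans-decalin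
Conditions: Ph3PCH3Br (4 equiv), KOt-Bu (3.8 equiv), toluene, 100 °C
Reagents that add atoms: methyltriphenylphosphonium bromide, [Br-].C[P+](c1ccccc1)(c1ccccc1)c1ccccc1
Why: Wittig methylenation under forcing conditions as used for 2,2,6-trisubstituted cyclohexanones; enolisation is possible only toward C8, whose equatorial α-methyl is the thermodynamic epimer (the axial epimer would be 1,3-diaxial to the C10 methyl).

Step 12
Reactants: 16 6α-[(tert-butyldimethylsilyl)oxy]-4,4,8α,10β-tetramethyl-9-methylene-trans-decalin
Product: 17 9α,11-epoxide of 16 (spiro-oxirane at C9, oxygen α, CH2 β)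
Conditions: mCPBA, NaHCO3, CH2Cl2, 0 °C
Reagents that add atoms: 3-chloroperbenzoic acid, OOC(=O)c1cccc(Cl)c1
Why: Prilezhaev epoxidation of the exocyclic 1,1-disubstituted alkene; the peracid should approach the α-face, anti to the axial C10 methyl on the adjacent carbon, placing the oxygen α (axial) at C9.

Step 13
Reactants: 18 furan-3-ylmethanol
Product: 20 3-(chloromethyl)furan, via furan-3-ylmethyl methanesulfonate 19 (not isolated)
Conditions: MsCl, 2,4,6-collidine, LiCl, DMF, 0 °C; used as a solution after extractive work-up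
Reagents that add atoms: lithium chloride, [Li+].[Cl-]
Why: Mesylation with in-situ SN2 displacement by chloride converts the furylmethyl alcohol to the chloride without free acid, which the furan would not tolerate.

Step 14
Reactants: 20 3-(chloromethyl)furan; 17 9α,11-epoxide of 16
Product: 22 6α-[(tert-butyldimethylsilyl)oxy]-15,16-epoxylabda-13(16),14-dien-9α-ol, via (furan-3-ylmethyl)magnesium chloride 21 (not isolated)
Conditions: Mg, THF, 0 °C (slow addition of 20); then CuI (10 mol%), 17, THF, −30 °C → rt; aq. NH4Cl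
Reagents that add atoms: none
Why: Copper-catalysed SN2 opening of a 1,1-disubstituted epoxide by a benzylic-type Grignard reagent at the unsubstituted carbon C11 forms C11–C12 and leaves the C9–O bond, and so the 9α configuration, untouched.

Step 15
Reactants: 22 6α-[(tert-butyldimethylsilyl)oxy]-15,16-epoxylabda-13(16),14-dien-9α-ol
Product: 24 6α-[(tert-butyldimethylsilyl)oxy]-9α,16-dihydroxylabd-13-en-16,15-olide (C15 carbonyl; C16 epimers), via furan endoperoxide 23 (not isolated)
Conditions: O2, hν (visible), tetraphenylporphyrin (cat.), i-Pr2NEt (5 equiv), CH2Cl2, −78 °C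
Reagents that add atoms: oxygen, O=O
Why: [4+2] cycloaddition of singlet oxygen to the furan, then Kornblum–DeLaMare-type opening of the endoperoxide by the hindered base, which removes the less hindered bridgehead proton at C15 so that the carbonyl forms distal to the side chain (the known regioselective photooxygenation of 3-alkylfurans); the C16 lactol centre is removed in step 16.

Step 16
Reactants: 24 6α-[(tert-butyldimethylsilyl)oxy]-9α,16-dihydroxylabd-13-en-16,15-olide
Product: 25 6α-[(tert-butyldimethylsilyl)oxy]-9α-hydroxylabd-13-en-16,15-olide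
Conditions: NaBH4, EtOH, 0 °C; then 1 M HCl to pH 3
Reagents that add atoms: none
Why: Borohydride reduces the open aldehyde form of the lactol and the γ-hydroxy acid relactonises to the β-substituted butenolide; the conjugated lactone is not reduced under these conditions.

Step 17
Reactants: 25 6α-[(tert-butyldimethylsilyl)oxy]-9α-hydroxylabd-13-en-16,15-olide
Product: 26 (13S)-6α-[(tert-butyldimethylsilyl)oxy]-9α,13-epoxylabdan-16,15-olide
Conditions: KOt-Bu (20 mol%), degassed THF, −20 °C → rt; chromatography, 13-epimer resubmitted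
Reagents that add atoms: none
Why: Intramolecular oxa-Michael addition (5-exo-trig) of the tertiary C9 alkoxide to C13 of the butenolide closes the tetrahydrofuran ring; the addition is reversible and the two C13 epimers differ only in whether C14 or C16 faces C17, so little facial bias is expected and the 13S epimer is to be isolated while the 13R epimer is re-equilibrated under the same conditions.

Step 18
Reactants: 26 (13S)-6α-[(tert-butyldimethylsilyl)oxy]-9α,13-epoxylabdan-16,15-olide
Product: 27 (13S)-9α,13-epoxy-6α-hydroxylabdan-16,15-olide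
Conditions: HF·pyridine, THF, 0 °C → rt
Reagents that add atoms: none
Why: Fluoride cleavage of the secondary silyl ether under acidic conditions, chosen so that no base can trigger retro-oxa-Michael opening and loss of the C13 configuration.

Step 19
Reactants: 27 (13S)-9α,13-epoxy-6α-hydroxylabdan-16,15-olide
Product: 28 (13S)-9α,13-epoxy-6-oxolabdan-16,15-olide
Conditions: Dess–Martin periodinane, NaHCO3, CH2Cl2, rt
Reagents that add atoms: none
Why: Dess–Martin oxidation of the equatorial secondary alcohol; the trans ring fusion at C5 is the stable one, so the adjacent stereocentre is not at risk.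

Step 20
Reactants: 28 (13S)-9α,13-epoxy-6-oxolabdan-16,15-olide
Product: 29 (13S)-9α,13-epoxy-6β-hydroxylabdan-16,15-olide
Conditions: NaBH4, MeOH/CH2Cl2, −20 °C
Reagents that add atoms: none
Why: Substrate-controlled ketone reduction: the β-face of C6 is shielded by the syn-axial C10 methyl and 4β-methyl, so hydride should add from the α-face and give the axial 6β-alcohol; the saturated γ-lactone is not reduced.

Step 21
Reactants: 29 (13S)-9α,13-epoxy-6β-hydroxylabdan-16,15-olide
Product: 30 target
Conditions: Ac2O, DMAP, pyridine, 40 °C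
Reagents that add atoms: acetic anhydride, CC(=O)OC(C)=O
Why: DMAP-catalysed acylation of the hindered axial alcohol with retention at C6 completes the target.

**Compound list**

1 | 4-methoxy-3-methylphenol | COc1ccc(O)cc1C | starting material
2 | 4,4-dimethoxy-3-methylcyclohexa-2,5-dien-1-one | COC1(OC)C=CC(=O)C=C1C | intermediate
3 | methylzinc enolate of ketone 4 | C[Zn]OC1=C[C@@H](C)C(OC)(OC)C(C)=C1 | intermediate
4 | (R)-4,4-dimethoxy-3,5-dimethylcyclohex-2-en-1-one | O=C1C[C@@H](C)C(OC)(OC)C(C)=C1 | intermediate
5 | (1S,5R)-4,4-dimethoxy-3,5-dimethylcyclohex-2-en-1-ol | O[C@H]1C[C@@H](C)C(OC)(OC)C(C)=C1 | intermediate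
6 | tert-butyl{[(1S,5R)-4,4-dimethoxy-3,5-dimethylcyclohex-2-en-1-yl]oxy}dimethylsilane | CC(C)(C)[Si](C)(C)O[C@H]1C[C@@H](C)C(OC)(OC)C(C)=C1 | intermediate
7 | (4S,6R)-4-[(tert-butyldimethylsilyl)oxy]-2,6-dimethylcyclohex-2-en-1-one | CC(C)(C)[Si](C)(C)O[C@H]1C[C@@H](C)C(=O)C(C)=C1 | intermediate
8 | 2-methylprop-2-en-1-ol (methallyl alcohol) | CC(=C)CO | starting material
9 | ethyl vinyl ether | C=COCC | starting material
10 | 3-(ethenyloxy)-2-methylprop-1-ene (methallyl vinyl ether) | CC(=C)COC=C | intermediate
11 | 4-methylpent-4-enal | CC(=C)CCC=O | intermediate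
12 | Giese adduct enolate (iron enolate, drawn as the free C9–C10 enolate; C4–C5 formed, aldehyde still open) | CC(C)(C)[Si](C)(C)O[C@H]1C[C@@H](C)C([O-])=C(C)[C@@H]1C(C)(C)CCC=O | intermediate
13 | 6α-[(tert-butyldimethylsilyl)oxy]-1α-hydroxy-4,4,8α,10β-tetramethyl-trans-decalin-9-one (5α-H) | CC(C)(C)[Si](C)(C)O[C@H]1C[C@@H](C)C(=O)[C@@]2(C)[C@@H](O)CCC(C)(C)[C@H]12 | intermediate
14 | 6α-[(tert-butyldimethylsilyl)oxy]-4,4,8α,10β-tetramethyl-trans-decal-1-en-9-one | CC(C)(C)[Si](C)(C)O[C@H]1C[C@@H](C)C(=O)[C@@]2(C)C=CCC(C)(C)[C@H]12 | intermediate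
15 | 6α-[(tert-butyldimethylsilyl)oxy]-4,4,8α,10β-tetramethyl-trans-decalin-9-one | CC(C)(C)[Si](C)(C)O[C@H]1C[C@@H](C)C(=O)[C@@]2(C)CCCC(C)(C)[C@H]12 | intermediate
16 | 6α-[(tert-butyldimethylsilyl)oxy]-4,4,8α,10β-tetramethyl-9-methylene-trans-decalin | CC(C)(C)[Si](C)(C)O[C@H]1C[C@@H](C)C(=C)[C@@]2(C)CCCC(C)(C)[C@H]12 | intermediate
17 | 9α,11-epoxide of 16 (spiro-oxirane at C9, oxygen α) | CC(C)(C)[Si](C)(C)O[C@H]1C[C@@H](C)[C@]3(CO3)[C@@]2(C)CCCC(C)(C)[C@H]12 | intermediate
18 | furan-3-ylmethanol | OCc1ccoc1 | starting material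
19 | furan-3-ylmethyl methanesulfonate | CS(=O)(=O)OCc1ccoc1 | intermediate
20 | 3-(chloromethyl)furan | ClCc1ccoc1 | intermediate
21 | (furan-3-ylmethyl)magnesium chloride | Cl[Mg]Cc1ccoc1 | intermediate
22 | 6α-[(tert-butyldimethylsilyl)oxy]-15,16-epoxylabda-13(16),14-dien-9α-ol (3-substituted furan) | CC(C)(C)[Si](C)(C)O[C@H]1C[C@@H](C)[C@](O)(CCc3ccoc3)[C@@]2(C)CCCC(C)(C)[C@H]12 | intermediate
23 | 2,5-endoperoxide of furan 22 | CC(C)(C)[Si](C)(C)O[C@H]1C[C@@H](C)[C@](O)(CCC3=CC4OOC3O4)[C@@]2(C)CCCC(C)(C)[C@H]12 | intermediate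
24 | 6α-[(tert-butyldimethylsilyl)oxy]-9α,16-dihydroxylabd-13-en-16,15-olide (C15 carbonyl; C16 epimers) | CC(C)(C)[Si](C)(C)O[C@H]1C[C@@H](C)[C@](O)(CCC3=CC(=O)OC3O)[C@@]2(C)CCCC(C)(C)[C@H]12 | intermediate
25 | 6α-[(tert-butyldimethylsilyl)oxy]-9α-hydroxylabd-13-en-16,15-olide | CC(C)(C)[Si](C)(C)O[C@H]1C[C@@H](C)[C@](O)(CCC3=CC(=O)OC3)[C@@]2(C)CCCC(C)(C)[C@H]12 | intermediate
26 | (13S)-6α-[(tert-butyldimethylsilyl)oxy]-9α,13-epoxylabdan-16,15-olide | CC(C)(C)[Si](C)(C)O[C@H]1C[C@@H](C)[C@]2(CC[C@]3(COC(=O)C3)O2)[C@@]2(C)CCCC(C)(C)[C@H]12 | intermediate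
27 | (13S)-9α,13-epoxy-6α-hydroxylabdan-16,15-olide | O[C@H]1C[C@@H](C)[C@]2(CC[C@]3(COC(=O)C3)O2)[C@@]2(C)CCCC(C)(C)[C@H]12 | intermediate
28 | (13S)-9α,13-epoxy-6-oxolabdan-16,15-olide | O=C1C[C@@H](C)[C@]2(CC[C@]3(COC(=O)C3)O2)[C@@]2(C)CCCC(C)(C)[C@H]12 | intermediate
29 | (13S)-9α,13-epoxy-6β-hydroxylabdan-16,15-olide | O[C@@H]1C[C@@H](C)[C@]2(CC[C@]3(COC(=O)C3)O2)[C@@]2(C)CCCC(C)(C)[C@H]12 | intermediate
30 | (5S,6R,8R,9R,10S,13S)-6β-acetoxy-9α,13-epoxylabdan-16,15-olide | CC(=O)O[C@@H]1C[C@@H](C)[C@]2(CC[C@]3(COC(=O)C3)O2)[C@@]2(C)CCCC(C)(C)[C@H]12 | target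

**Step count**

Total: 21 steps. Longest linear sequence: 18 steps (1–5, 8–12, 14–21).

**Steps most likely to fail**

Step 8. The tertiary radical may be reduced before it adds, or add to C5 without facial control; the iron enolate may be protonated before it reaches the aldehyde; closure may give the cis-fused ring.

Step 17. The oxa-Michael closure is reversible, so conversion may stall at an unfavourable equilibrium with 25; C13 may form without facial preference; the base may deconjugate or degrade the butenolide. Fallback (irreversible halo-etherification; from 17, back to 26): epoxide 17 is opened at C11 with the dianion of 3-methylbut-3-en-1-ol (n-BuLi, TMEDA, Et2O/hexane, then 17) to give 6α-[(tert-butyldimethylsilyl)oxy]labd-13(16)-ene-9α,15-diol F1. Iodoetherification (I2, NaHCO3, MeCN, 0 °C) closes the tetrahydrofuran by 5-exo attack of the tertiary hydroxyl on C13 and, after separation from the C13 epimer, should give (13S)-6α-[(tert-butyldimethylsilyl)oxy]-9α,13-epoxy-16-iodolabdan-15-ol F2. TEMPO/PhI(OAc)2 (MeCN/H2O) oxidises the primary alcohol to (13S)-6α-[(tert-butyldimethylsilyl)oxy]-9α,13-epoxy-16-iodolabdan-15-oic acid F3, and Cs2CO3 in DMF (60 °C) closes the lactone by carboxylate displacement of iodide, giving 26. Ring closure then no longer depends on an equilibrium, and the facial preference of the kinetic iodonium opening is independent of that of the conjugate addition.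

Step 14. Wurtz coupling may occur while the furylmethyl Grignard reagent forms; this ambident reagent may attack through C2 of the furan; magnesium halide may rearrange the hindered epoxide faster than substitution occurs at the neopentyl-type C11. Fallback (sulfone-stabilised carbanion; from 20 and 17, back to 22): chloride 20 is converted with PhSO2Na (DMF, rt) to 3-[(phenylsulfonyl)methyl]furan F4. After deprotonation with n-BuLi (THF/DMPU, −78 °C → rt) it opens epoxide 17 at C11 to give the γ-hydroxy sulfone 6α-[(tert-butyldimethylsilyl)oxy]-15,16-epoxy-12-(phenylsulfonyl)labda-13(16),14-dien-9α-ol F5 (C12 epimers). Reductive desulfonylation (6% Na/Hg, Na2HPO4, MeOH, −20 °C) gives 22; the hydroxyl is γ to the sulfone, so no Julia-type elimination can occur.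

**Further compounds**

F1 | step 17 | 6α-[(tert-butyldimethylsilyl)oxy]labd-13(16)-ene-9α,15-diol | CC(C)(C)[Si](C)(C)O[C@H]1C[C@@H](C)[C@](O)(CCC(=C)CCO)[C@@]2(C)CCCC(C)(C)[C@H]12
F2 | step 17 | (13S)-6α-[(tert-butyldimethylsilyl)oxy]-9α,13-epoxy-16-iodolabdan-15-ol | CC(C)(C)[Si](C)(C)O[C@H]1C[C@@H](C)[C@]2(CC[C@@](CI)(CCO)O2)[C@@]2(C)CCCC(C)(C)[C@H]12
F3 | step 17 | (13S)-6α-[(tert-butyldimethylsilyl)oxy]-9α,13-epoxy-16-iodolabdan-15-oic acid | CC(C)(C)[Si](C)(C)O[C@H]1C[C@@H](C)[C@]2(CC[C@@](CI)(CC(=O)O)O2)[C@@]2(C)CCCC(C)(C)[C@H]12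
F4 | step 14 | 3-[(phenylsulfonyl)methyl]furan | O=S(=O)(Cc1ccoc1)c1ccccc1
F5 | step 14 | 6α-[(tert-butyldimethylsilyl)oxy]-15,16-epoxy-12-(phenylsulfonyl)labda-13(16),14-dien-9α-ol (C12 epimers) | CC(C)(C)[Si](C)(C)O[C@H]1C[C@@H](C)[C@](O)(CC(c3ccoc3)S(=O)(=O)c3ccccc3)[C@@]2(C)CCCC(C)(C)[C@H]12
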